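# Proposed synthesis of 5,2',3'-trihydroxy-3,7,8-trimethoxyflavone (26)

## Analysis of the target

The target 26 is a flavone: a benzene ring A fused to a 4-pyranone ring C (4H-chromen-4-one), with a 2,3-dihydroxyphenyl ring B on C2. It has no stereocentre, so the problem is one of regiochemistry and of telling six oxygen substituents apart: methyl ethers on O3, O7 and O8, free hydroxyls on C5, C2' and C3'. Ring A carries oxygen at C5, C7, C8 and C8a and hydrogen only at C6. This 5,7,8 pattern cannot be laid down reliably by electrophilic substitution of a simple phenol, and under strong acid it can isomerise to the 5,6,7 pattern by opening and reclosure of ring C (Wessely–Moser rearrangement). The sensitive parts are the catechol of ring B (oxidised easily in base), the 5,8-dioxygenated ring A (a quinone forms if both oxygens are free) and the pyranone (opened at C2 by strong nucleophiles). The 5-hydroxyl is hydrogen-bonded to the C4 carbonyl, so it is the least nucleophilic phenol and its methyl ether is the one a chelating Lewis acid removes first; both facts are used. The plan rests on one feature: O1 and C4 sit on the neighbouring ring A carbons C8a and C4a, and C5, next to C4a, bears oxygen. A ring A aryne spanning C4a–C8a with a methoxy group on C5 is therefore polarised to accept oxygen at C8a and carbon at C4a.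

## Retrosynthetic reasoning

**26 ⇒ 25.** The two benzylic O–C bonds on ring B are cut last. The catechol must stay masked through base, fluoride, Lewis acid and oxidant, and benzyl ethers leave by hydrogenolysis without touching the three methyl ethers or the pyranone.

**25 ⇒ 24 ⇒ 22.** The O8–CH3 bond and then the C8–O8 bond are cut. C8 is para to the 5-hydroxyl, the position that a phenoxide oxidation of the Elbs type reaches. The new hydroxyl of 24 is the only phenol not hydrogen-bonded to the carbonyl, so one equivalent of a methylating agent should find it. The cut is made here and not at the aryne stage, because an aryne already carrying the C8 oxygen would have oxygen on both sides of the triple bond and would lose its orientational bias. The gain is a symmetric, cheap ring A precursor.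

**22 ⇒ 21.** The 5-hydroxyl is traced back to its methyl ether. The C5 oxygen has to enter the key step small and protected, since it polarises the aryne. Afterwards it lies peri to the carbonyl, where chelation should allow its cleavage in the presence of the 3- and 7-methyl ethers and the benzyl ethers.

**21 ⇒ 8 + 17.** Ring C is cut at O1–C8a, C4–C4a and O1–C2. Ring A becomes aryne 18, released from silyl triflate 8. Acid 17 holds C2, C3, C4 and ring B, and its carboxyl group supplies both C4 and O1. Other cuts through ring C would need a fully oxygenated ring A with the ortho oxygen/acyl relationship already in place; here the insertion creates that relationship. The forward reaction must add the carboxylate oxygen to C8a, move the acyl carbon to C4a, and let the phenoxide displace methoxide from C2.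

**8 ⇒ 6 ⇒ 2 ⇒ 1.** The O–S bond of the triflate and the C2–Si bond are cut. The silyl group is placed by directed metalation between the carbamate oxygen and a methoxy group of 2. Phenol 1 is symmetric, so only one such position exists.

**17 ⇒ 16 ⇒ 15 ⇒ 11 + 12; 11 ⇒ 9.** The acid comes from ester 16, the enol O–CH3 bond is cut to give keto ester 15, and the bond between the ketone carbon and the α-carbon is cut to give acyl donor 13 (from 11) and enolate 14 (from 12). Acid 11 comes from 9 by benzylation. All of this is standard enolate chemistry, so the uncertainty of the route stays in the key step.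

## Alternatives that were turned down

**Alternative 1:** Ring A, not ring C, is taken apart. Four ring A bonds (C4a–C8a, C5–C6, C6–C7, C8–C8a) are traced back to an unsaturated α-diazo ketone and a silyloxy alkyne (Danheiser benzannulation). Irradiation would cause Wolff rearrangement to a vinylketene, which adds [2+2] to the ynol silyl ether. Four-electron opening of the cyclobutenone and six-electron closure of the dienylketene on warming would give the pentasubstituted phenol A1, 2-[(Z)-1,2-dimethoxyethenyl]-5,6-dimethoxy-3-{[tri(propan-2-yl)silyl]oxy}phenol.
- For: every ring A oxygen is placed by construction and differentiated (free hydroxyl for O1, silyl ether on O5, methyl ethers on O7 and O8). On this point it is stronger than the chosen plan, which needs a late C–H oxidation and an ether cleavage on ring A.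
- Against: A1 contains neither C2, ring B nor ring C. Aroylation with 13, unmasking of the enol ether at C4, ring closure and desilylation would still follow, so the steps saved on ring A are spent again. Both partners are multi-step and fragile, and the dimethoxyethenyl group is an electron-rich alkene that competes with the alkyne for the ketene under irradiation.
- Comparison: the chosen plan closes ring C and joins ring A to the three-carbon unit carrying ring B in one operation, from fragments of three and four steps. Its price is an Elbs oxidation of modest efficiency.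

**Alternative 2:** C4–C4a and C3–C4 are cut, and C4 comes from carbon monoxide A3. A ring A aryl iodide, A3 and the enolate of the ring B methoxymethyl ketone would be joined by a zerovalent palladium catalyst bearing a wide-bite-angle bisphosphine (carbonylative α-arylation). The product would be diketone A2, racemic 1-[2,3-bis(benzyloxy)phenyl]-2-methoxy-3-[3,4,6-trimethoxy-2-(methoxymethoxy)phenyl]propane-1,3-dione. Acid would then remove the methoxymethyl group and close ring C by cyclodehydration.
- For: it is convergent, ring A arrives with its full 5,7,8-oxygenation (no Elbs step), and the diketone-to-flavone closure is among the most dependable reactions of flavonoid chemistry. On these points it is equal or stronger.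
- Against: oxidative addition must occur at an iodide flanked by two ortho oxygens on a very electron-rich ring. The aroyl palladium species must then be attacked by a hindered α-oxygenated enolate to form a tertiary carbon, with direct arylation, reduction and O-acylation as competitors. The iodide is a pentasubstituted benzene with four differentiated oxygens and no short synthesis, so the ring A problem is moved, not solved. The key step closes no ring.
- Comparison: the chosen plan gets its ring A fragment in three steps from a symmetric phenol, the aryne carries its own regiochemical bias, and no toxic gas is needed. Against it stands the late oxidation.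

**Alternative 3:** Kojic acid A5 would supply ring C (O1, C2, C3 with its oxygen, C4, C4a, C8a) and, through its hydroxymethyl carbon, C8. Ring A would be closed last at C4a–C5. A pyranone bearing ring B at C2 and a methoxylated β-keto ester chain at C8a would be converted by a magnesium alkoxide or excess lithium amide base into a dienolate. Its C4a carbon would attack the ester carbonyl (intramolecular Claisen condensation), and tautomerisation would give resorcinol A4, 2-[2,3-bis(benzyloxy)phenyl]-5,7-dihydroxy-3,8-dimethoxy-4H-chromen-4-one.
- For: it has the shortest endgame of all (methylation of the unchelated 7-hydroxyl, then hydrogenolysis). The 8-methoxy group and free 5-hydroxyl arise directly, with no oxidation and no demethylation. Here it is clearly stronger than the chosen plan.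
- Against: C4a is the α-carbon of a cross-conjugated pyranone and is nucleophilic only through a vinylogous dienolate. The most acidic protons lie between the two side-chain carbonyls, and once they are removed the ester is held as an enolate and is no longer electrophilic. The closure therefore depends on a polyanion or chelate, and alkoxide bases can open the pyranone at C2. The precursor also needs arylation next to the ring oxygen with an ortho-substituted aryl group and a multi-step extension of the hydroxymethyl carbon.
- Comparison: the chosen plan places its risk in a step with close precedent, reached after short sequences, and accepts a longer endgame in exchange.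

Key step: step 8

Remark on the chemistry: enol ether 16 and acid 17 are drawn as the Z isomers (the two methoxy groups cis), the geometry expected from O-methylation of the dissociated enolate. The E isomers would follow the same course and converge on 21, so the geometry is not a requirement of the route.

## Route

Step 1
Reactants: 1 3,5-dimethoxyphenol
Product: 2 3,5-dimethoxyphenyl N-(propan-2-yl)carbamate
Conditions: iPrNCO, Et3N (cat.), CH2Cl2, rt
Reagents that add atoms: isopropyl isocyanate, CC(C)N=C=O
Why: Base-catalysed addition of the phenol to the isocyanate gives the N-monoalkyl carbamate, which directs the metalation of step 2 and can later be removed by E1cB elimination.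

Step 2
Reactants: 2 3,5-dimethoxyphenyl N-(propan-2-yl)carbamate
Product: 6 3,5-dimethoxy-2-(trimethylsilyl)phenyl N-(propan-2-yl)carbamate, via N-silyl carbamate 3 (not isolated), via ortho-lithiated carbamate 4 (not isolated), via N,C-disilylated carbamate 5 (not isolated)
Conditions: TBSOTf, TMEDA, Et2O, 0 °C to rt; n-BuLi, TMEDA, −78 °C; TMSCl, −78 °C to rt; aq. NaHSO4
Reagents that add atoms: chlorotrimethylsilane, C[Si](C)(C)Cl
Why: Directed ortho-metalation: transient N-silylation masks the N–H, and n-BuLi/TMEDA removes the proton at C2, flanked by the carbamate oxygen (the stronger director) and a methoxy group. C2 and C6 are equivalent by symmetry, so one aryl silane should result, and the N–Si bond is hydrolysed on work-up.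

Step 3
Reactants: 6 3,5-dimethoxy-2-(trimethylsilyl)phenyl N-(propan-2-yl)carbamate
Product: 8 3,5-dimethoxy-2-(trimethylsilyl)phenyl trifluoromethanesulfonate, via 3,5-dimethoxy-2-(trimethylsilyl)phenolate 7 (not isolated)
Conditions: DBU, Et2NH, MeCN, 40 °C; then PhNTf2, rt
Reagents that add atoms: N-phenylbis(trifluoromethanesulfonimide), O=S(=O)(N(c1ccccc1)S(=O)(=O)C(F)(F)F)C(F)(F)F
Why: DBU removes the N–H proton and the carbamate fragments by E1cB elimination to the phenoxide and isopropyl isocyanate, which diethylamine scavenges; the phenoxide is triflated in the same flask. The conditions are basic and fluoride-free, so the aryl–silicon bond should survive.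

Step 4
Reactants: 9 2,3-dihydroxybenzoic acid
Product: 11 2,3-bis(benzyloxy)benzoic acid, via benzyl 2,3-bis(benzyloxy)benzoate 10 (not isolated)
Conditions: BnBr (3.3 equiv), K2CO3, DMF, 60 °C, N2; then aq. NaOH, MeOH, 70 °C; HCl
Reagents that add atoms: benzyl bromide, BrCc1ccccc1; sodium hydroxide, [Na+].[OH-]
Why: Williamson alkylation of both phenols and the carboxylate, then saponification of the benzyl ester in the same flask. Benzyl ethers should withstand every later reagent and leave by hydrogenolysis at the end.

Step 5
Reactants: 11 2,3-bis(benzyloxy)benzoic acid; 12 methyl methoxyacetate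
Product: 15 methyl 3-[2,3-bis(benzyloxy)phenyl]-2-methoxy-3-oxopropanoate (racemic), via 2,3-bis(benzyloxy)benzoyl chloride 13 (not isolated), via lithium enolate 14 (not isolated)
Conditions: 11, (COCl)2, DMF (cat.), CH2Cl2, 0 °C to rt, concentrate; 12 (2.2 equiv), LiN(iPr)2 (2.2 equiv), THF, −78 °C; add 13, −78 °C; aq. NH4Cl
Reagents that add atoms: none
Why: Claisen-type C-acylation of a preformed lithium ester enolate by an acid chloride; two equivalents of enolate are used because the β-keto ester is deprotonated as it forms. The stereocentre at C2 is not controlled and disappears in step 6.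

Step 6
Reactants: 15 methyl 3-[2,3-bis(benzyloxy)phenyl]-2-methoxy-3-oxopropanoate
Product: 16 methyl (Z)-3-[2,3-bis(benzyloxy)phenyl]-2,3-dimethoxyprop-2-enoate
Conditions: Cs2CO3, Me2SO4, DMF, 0 °C to rt
Reagents that add atoms: dimethyl sulfate, COS(=O)(=O)OC
Why: O-alkylation of a dissociated cesium enolate by a hard methylating agent in a dipolar aprotic solvent; the fully substituted, methoxy-bearing α-carbon disfavours C-methylation. The extended (W-shaped) enolate should give mainly the Z enol ether.

Step 7
Reactants: 16 methyl (Z)-3-[2,3-bis(benzyloxy)phenyl]-2,3-dimethoxyprop-2-enoate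
Product: 17 (Z)-3-[2,3-bis(benzyloxy)phenyl]-2,3-dimethoxyprop-2-enoic acid
Conditions: LiOH·H2O, THF/MeOH/H2O, 40 °C; then 0.5 M HCl to pH 3–4, 0 °C
Reagents that add atoms: lithium hydroxide, [Li+].[OH-]
Why: Ester saponification; the β-carbon is tetrasubstituted and electron-rich, so hydroxide should attack the ester carbonyl and not add in conjugate fashion. Cold, mild acidification avoids hydrolysis of the enol ether and decarboxylation.

Step 8
Reactants: 8 3,5-dimethoxy-2-(trimethylsilyl)phenyl trifluoromethanesulfonate; 17 (Z)-3-[2,3-bis(benzyloxy)phenyl]-2,3-dimethoxyprop-2-enoic acid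
Product: 21 2-[2,3-bis(benzyloxy)phenyl]-3,5,7-trimethoxy-4H-chromen-4-one, via 3,5-dimethoxybenzyne 18 (not isolated), via ortho-cesiated aryl ester 19 (not isolated), via cesium ketophenolate 20 (not isolated)
Conditions: 8 (1.5 equiv), CsF (4 equiv), THF, 125 °C, sealed tube
Reagents that add atoms: none
Why: Proposed new method: fluoride removes the silyl group of 8 and triflate leaves to give aryne 18; the cesium carboxylate of 17 adds through oxygen to the aryne carbon remote from the flanking methoxy group (the future C8a), because this puts the aryl anion on the carbon next to that methoxy group (the future C4a), where the σ-withdrawing oxygen stabilises it. Anion 19 then attacks its own ester carbonyl through a four-membered transition state (an anionic Fries-type 1,3 O-to-C acyl shift), forming C4–C4a and releasing phenoxide 20. The phenoxide oxygen adds 6-endo-trig to the β-carbon of the vinylogous ester and methoxide is expelled (addition–elimination), forming O1–C2 and closing ring C. The closest known reactions are the fluoride-induced insertion of arynes into the C–O bond of carboxylic acids to give o-hydroxyaryl ketones, and the same insertion with cinnamic acids, where the phenoxide ends the sequence by oxa-Michael addition to give chromanones; ending it by addition–elimination on a β-alkoxyacrylic acid has not been shown. No stereocentre is formed, and because C2 passes through an sp3 adduct before methoxide leaves, both alkene geometries of 17 should converge on 21. Two selectivities are needed: the orientation of addition to the aryne, secured by the methoxy group next to the triple bond (the second methoxy group is meta to the attacked carbon and does not oppose it), and acyl transfer in preference to protonation of 19, which the high temperature and aprotic medium are meant to favour.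

Step 9
Reactants: 21 2-[2,3-bis(benzyloxy)phenyl]-3,5,7-trimethoxy-4H-chromen-4-one
Product: 22 2-[2,3-bis(benzyloxy)phenyl]-5-hydroxy-3,7-dimethoxy-4H-chromen-4-one
Conditions: MgI2 (from Mg and I2 in Et2O), toluene, 80 °C; aq. HCl, Na2S2O3
Reagents that add atoms: none
Why: Chelation-assisted demethylation: magnesium bridges the C4 carbonyl and the peri 5-methoxy oxygen in a six-membered chelate and iodide removes the methyl group by SN2 attack. The 3-methoxy group could only form a five-membered chelate, and the 7-methoxy and benzyl ethers are not chelated.

Step 10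
Reactants: 22 2-[2,3-bis(benzyloxy)phenyl]-5-hydroxy-3,7-dimethoxy-4H-chromen-4-one
Product: 24 2-[2,3-bis(benzyloxy)phenyl]-5,8-dihydroxy-3,7-dimethoxy-4H-chromen-4-one, via potassium 8-sulfate 23 (not isolated)
Conditions: K2S2O8, aq. KOH, pyridine, 15–20 °C; acidify, extract unchanged 22; aqueous phase, HCl, Na2SO3, 80 °C
Reagents that add atoms: potassium peroxydisulfate, [K+].[K+].[O-]S(=O)(=O)OOS(=O)(=O)[O-]
Why: Elbs persulfate oxidation: the 5-phenoxide attacks peroxydisulfate through its para carbon C8 to give the aryl sulfate, which warm dilute acid hydrolyses to the quinol. Ring A holds the only free phenol, so ring B should not be touched, and para attack is preferred over ortho attack at C6.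

Step 11
Reactants: 24 2-[2,3-bis(benzyloxy)phenyl]-5,8-dihydroxy-3,7-dimethoxy-4H-chromen-4-one
Product: 25 2-[2,3-bis(benzyloxy)phenyl]-5-hydroxy-3,7,8-trimethoxy-4H-chromen-4-one
Conditions: MeI (1.05 equiv), K2CO3 (1.1 equiv), acetone, rt, Ar
Reagents that add atoms: iodomethane, CI
Why: Williamson methylation with one equivalent of reagent; the 5-hydroxyl is hydrogen-bonded to the carbonyl and much less nucleophilic than the 8-hydroxyl, so O8 should be methylated alone. Argon keeps the quinol from oxidising to the quinone.

Step 12
Reactants: 25 2-[2,3-bis(benzyloxy)phenyl]-5-hydroxy-3,7,8-trimethoxy-4H-chromen-4-one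
Product: 26 2-(2,3-dihydroxyphenyl)-5-hydroxy-3,7,8-trimethoxy-4H-chromen-4-one
Conditions: H2 (1 atm), 10% Pd/C, EtOAc/MeOH, rt
Reagents that add atoms: none
Why: Hydrogenolysis of the two benzyl ethers; the tetrasubstituted, conjugated C2=C3 bond and the methyl ethers should not react under these neutral conditions, which also exclude acid-induced rearrangement of ring A.

## Compound list

1 | 3,5-dimethoxyphenol | COc1cc(O)cc(OC)c1 | starting material
2 | 3,5-dimethoxyphenyl N-(propan-2-yl)carbamate | COc1cc(OC)cc(OC(=O)NC(C)C)c1 | intermediate
3 | 3,5-dimethoxyphenyl N-[tert-butyl(dimethyl)silyl]-N-(propan-2-yl)carbamate | COc1cc(OC)cc(OC(=O)N(C(C)C)[Si](C)(C)C(C)(C)C)c1 | intermediate (not isolated)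
4 | 2-lithio-3,5-dimethoxyphenyl N-[tert-butyl(dimethyl)silyl]-N-(propan-2-yl)carbamate | [Li]c1c(OC)cc(OC)cc1OC(=O)N(C(C)C)[Si](C)(C)C(C)(C)C | intermediate (not isolated)
5 | 3,5-dimethoxy-2-(trimethylsilyl)phenyl N-[tert-butyl(dimethyl)silyl]-N-(propan-2-yl)carbamate | COc1cc(OC)c([Si](C)(C)C)c(OC(=O)N(C(C)C)[Si](C)(C)C(C)(C)C)c1 | intermediate (not isolated)
6 | 3,5-dimethoxy-2-(trimethylsilyl)phenyl N-(propan-2-yl)carbamate | COc1cc(OC)c([Si](C)(C)C)c(OC(=O)NC(C)C)c1 | intermediate
7 | 3,5-dimethoxy-2-(trimethylsilyl)phenol (present as its DBU salt) | COc1cc(O)c([Si](C)(C)C)c(OC)c1 | intermediate (not isolated)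
8 | 3,5-dimethoxy-2-(trimethylsilyl)phenyl trifluoromethanesulfonate | COc1cc(OC)c([Si](C)(C)C)c(OS(=O)(=O)C(F)(F)F)c1 | intermediate
9 | 2,3-dihydroxybenzoic acid | OC(=O)c1cccc(O)c1O | starting material
10 | benzyl 2,3-bis(benzyloxy)benzoate | O=C(OCc1ccccc1)c1cccc(OCc2ccccc2)c1OCc1ccccc1 | intermediate (not isolated)
11 | 2,3-bis(benzyloxy)benzoic acid | OC(=O)c1cccc(OCc2ccccc2)c1OCc1ccccc1 | intermediate
12 | methyl methoxyacetate | COCC(=O)OC | starting material
13 | 2,3-bis(benzyloxy)benzoyl chloride | ClC(=O)c1cccc(OCc2ccccc2)c1OCc1ccccc1 | intermediate (not isolated)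
14 | lithium (E)-1,2-dimethoxyethen-1-olate (chelated enolate of 12; geometry without consequence) | CO/C=C(/OC)O[Li] | intermediate (not isolated)
15 | methyl 3-[2,3-bis(benzyloxy)phenyl]-2-methoxy-3-oxopropanoate (racemic, configurationally labile) | COC(=O)C(OC)C(=O)c1cccc(OCc2ccccc2)c1OCc1ccccc1 | intermediate
16 | methyl (Z)-3-[2,3-bis(benzyloxy)phenyl]-2,3-dimethoxyprop-2-enoate | COC(=O)/C(OC)=C(/OC)c1cccc(OCc2ccccc2)c1OCc1ccccc1 | intermediate
17 | (Z)-3-[2,3-bis(benzyloxy)phenyl]-2,3-dimethoxyprop-2-enoic acid | OC(=O)/C(OC)=C(/OC)c1cccc(OCc2ccccc2)c1OCc1ccccc1 | intermediate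
18 | 3,5-dimethoxybenzyne (1,2-didehydro-3,5-dimethoxybenzene) | COC1=CC(OC)=CC#C1 | intermediate (not isolated)
19 | 2-cesio-3,5-dimethoxyphenyl (Z)-3-[2,3-bis(benzyloxy)phenyl]-2,3-dimethoxyprop-2-enoate | COc1cc(OC)c([Cs])c(OC(=O)/C(OC)=C(/OC)c2cccc(OCc3ccccc3)c2OCc2ccccc2)c1 | intermediate (not isolated)
20 | cesium 2-{(Z)-3-[2,3-bis(benzyloxy)phenyl]-2,3-dimethoxyprop-2-enoyl}-3,5-dimethoxyphenolate | COc1cc(OC)c(C(=O)/C(OC)=C(/OC)c2cccc(OCc3ccccc3)c2OCc2ccccc2)c([O-])c1.[Cs+] | intermediate (not isolated)
21 | 2-[2,3-bis(benzyloxy)phenyl]-3,5,7-trimethoxy-4H-chromen-4-one | COc1cc(OC)c2c(=O)c(OC)c(-c3cccc(OCc4ccccc4)c3OCc3ccccc3)oc2c1 | intermediate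
22 | 2-[2,3-bis(benzyloxy)phenyl]-5-hydroxy-3,7-dimethoxy-4H-chromen-4-one | COc1cc(O)c2c(=O)c(OC)c(-c3cccc(OCc4ccccc4)c3OCc3ccccc3)oc2c1 | intermediate
23 | potassium 2-[2,3-bis(benzyloxy)phenyl]-5-hydroxy-3,7-dimethoxy-4-oxo-4H-chromen-8-yl sulfate | COc1cc(O)c2c(=O)c(OC)c(-c3cccc(OCc4ccccc4)c3OCc3ccccc3)oc2c1OS(=O)(=O)[O-].[K+] | intermediate (not isolated)
24 | 2-[2,3-bis(benzyloxy)phenyl]-5,8-dihydroxy-3,7-dimethoxy-4H-chromen-4-one | COc1cc(O)c2c(=O)c(OC)c(-c3cccc(OCc4ccccc4)c3OCc3ccccc3)oc2c1O | intermediate
25 | 2-[2,3-bis(benzyloxy)phenyl]-5-hydroxy-3,7,8-trimethoxy-4H-chromen-4-one | COc1cc(O)c2c(=O)c(OC)c(-c3cccc(OCc4ccccc4)c3OCc3ccccc3)oc2c1OC | intermediate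
26 | 2-(2,3-dihydroxyphenyl)-5-hydroxy-3,7,8-trimethoxy-4H-chromen-4-one (5,2',3'-trihydroxy-3,7,8-trimethoxyflavone) | COc1cc(O)c2c(=O)c(OC)c(-c3cccc(O)c3O)oc2c1OC | target

## Step count and least certain steps

Total step count: 12. Longest linear sequence: 9 steps (steps 4 to 12, from 9). The aryne branch (steps 1 to 3) joins at step 8.

**Step 8 (key step, proposed new method).**
- What may go wrong: the aryl anion 19 may be protonated before acyl transfer, so the sequence stops at simple O-arylation. The anion may attack the β-carbon instead of the carbonyl, which leads into the isomeric 4-arylcoumarin series. The hindered, electron-rich β-carbon may resist ring closure, so the open hydroxy ketone is left. Released methoxide may consume aryne.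
- Remedy within the strategy: if the open ketone accumulates, brief acid treatment should close it.
- Fallback by known chemistry, setting out from 1 and 11 and returning at 21: phenol 1 would be C-acylated ortho to the hydroxyl with methoxyacetic acid in BF3·OEt2 at 90 °C (Fries-type acylation, the ortho ketone held as its difluoroboron chelate). This gives 1-(2-hydroxy-4,6-dimethoxyphenyl)-2-methoxyethan-1-one F1. Its phenol would be esterified with acid chloride 13 (from 11) in pyridine to give 3,5-dimethoxy-2-(methoxyacetyl)phenyl 2,3-bis(benzyloxy)benzoate F2. KOH in pyridine at 50 °C (Baker–Venkataraman rearrangement) would move the aroyl group to carbon, giving racemic 1-[2,3-bis(benzyloxy)phenyl]-3-(2-hydroxy-4,6-dimethoxyphenyl)-2-methoxypropane-1,3-dione F3. Cyclodehydration (NaOAc, AcOH, 100 °C) would then give 21.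

**Step 10 (Elbs oxidation).**
- What may go wrong: incomplete conversion and oxidative degradation, both usual for persulfate oxidations, made worse by the low solubility of the lipophilic phenoxide in aqueous base.
- Fallback, from 21 to 25: bromination with NBS (DMF, 0 °C) at C8, the less hindered of the two open ring A positions, would give 2-[2,3-bis(benzyloxy)phenyl]-8-bromo-3,5,7-trimethoxy-4H-chromen-4-one F4. Ullmann-type methoxylation (NaOMe, CuBr, MeOH/DMF, 110 °C) would give 2-[2,3-bis(benzyloxy)phenyl]-3,5,7,8-tetramethoxy-4H-chromen-4-one F5. The chelation-controlled demethylation of step 9 (MgI2) applied to F5 would give 25 directly.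

**Step 6 (enol O-methylation).**
- What may go wrong: competing C-methylation of the ambident enolate, giving a quaternary keto ester.
- Fallback, from 15 to 16: acid-catalysed ketalisation (HC(OMe)3, MeOH, TsOH cat.) would give methyl 3-[2,3-bis(benzyloxy)phenyl]-2,3,3-trimethoxypropanoate F6. Elimination of methanol with TMSOTf and iPr2NEt in CH2Cl2 would give 16. No enolate is alkylated, so the C/O question does not arise.

**Step 9 (selective 5-O-demethylation).**
- What may go wrong: partial loss of the benzyl ethers or of the 3-methyl ether under the Lewis acid, or slow conversion.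
- Fallback, from 21 to 22: BCl3 in CH2Cl2 (−78 to 0 °C) would deliberately cleave the chelated 5-methyl ether and both benzyl ethers, giving 2-(2,3-dihydroxyphenyl)-5-hydroxy-3,7-dimethoxy-4H-chromen-4-one F7. The two unchelated ring B phenols would then be re-benzylated (BnBr 2.1 equiv, K2CO3, acetone), the hydrogen-bonded 5-hydroxyl being the least reactive, to return 22.

**Step 2 (ortho-silylation).**
- What may go wrong: competing lithiation at C4 between the two methoxy groups, or migration of the carbamoyl group to carbon (anionic Fries rearrangement) on warming.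
- Fallback, from 1 to 8: bromination of 1 with NBS (CH2Cl2, −78 °C) would give 2-bromo-3,5-dimethoxyphenol F8, to be separated from any 4-bromo isomer. O-silylation with (Me3Si)2NH would give (2-bromo-3,5-dimethoxyphenoxy)trimethylsilane F9. n-BuLi at −100 °C would cause bromine–lithium exchange and a 1,3 O-to-C silyl shift, and trapping the lithium phenoxide with Tf2O would give 8.

## Further compounds

F1 | step 8 | 1-(2-hydroxy-4,6-dimethoxyphenyl)-2-methoxyethan-1-one | COCC(=O)c1c(O)cc(OC)cc1OC
F2 | step 8 | 3,5-dimethoxy-2-(methoxyacetyl)phenyl 2,3-bis(benzyloxy)benzoate | COCC(=O)c1c(OC)cc(OC)cc1OC(=O)c1cccc(OCc2ccccc2)c1OCc1ccccc1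
F3 | step 8 | racemic 1-[2,3-bis(benzyloxy)phenyl]-3-(2-hydroxy-4,6-dimethoxyphenyl)-2-methoxypropane-1,3-dione | COC(C(=O)c1c(O)cc(OC)cc1OC)C(=O)c1cccc(OCc2ccccc2)c1OCc1ccccc1
F4 | step 10 | 2-[2,3-bis(benzyloxy)phenyl]-8-bromo-3,5,7-trimethoxy-4H-chromen-4-one | COc1cc(OC)c2c(=O)c(OC)c(-c3cccc(OCc4ccccc4)c3OCc3ccccc3)oc2c1Br
F5 | step 10 | 2-[2,3-bis(benzyloxy)phenyl]-3,5,7,8-tetramethoxy-4H-chromen-4-one | COc1cc(OC)c2c(=O)c(OC)c(-c3cccc(OCc4ccccc4)c3OCc3ccccc3)oc2c1OC
F6 | step 6 | racemic methyl 3-[2,3-bis(benzyloxy)phenyl]-2,3,3-trimethoxypropanoate | COC(=O)C(OC)C(OC)(OC)c1cccc(OCc2ccccc2)c1OCc1ccccc1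
F7 | step 9 | 2-(2,3-dihydroxyphenyl)-5-hydroxy-3,7-dimethoxy-4H-chromen-4-one | COc1cc(O)c2c(=O)c(OC)c(-c3cccc(O)c3O)oc2c1
F8 | step 2 | 2-bromo-3,5-dimethoxyphenol | COc1cc(O)c(Br)c(OC)c1
F9 | step 2 | (2-bromo-3,5-dimethoxyphenoxy)trimethylsilane | COc1cc(O[Si](C)(C)C)c(Br)c(OC)c1
A1 | alternative 1 | 2-[(Z)-1,2-dimethoxyethenyl]-5,6-dimethoxy-3-{[tri(propan-2-yl)silyl]oxy}phenol | CO/C=C(OC)/c1c(O)c(OC)c(OC)cc1O[Si](C(C)C)(C(C)C)C(C)C
A2 | alternative 2 | racemic 1-[2,3-bis(benzyloxy)phenyl]-2-methoxy-3-[3,4,6-trimethoxy-2-(methoxymethoxy)phenyl]propane-1,3-dione | COCOc1c(C(=O)C(OC)C(=O)c2cccc(OCc3ccccc3)c2OCc2ccccc2)c(OC)cc(OC)c1OC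
A3 | alternative 2 | carbon monoxide | [C-]#[O+]
A4 | alternative 3 | 2-[2,3-bis(benzyloxy)phenyl]-5,7-dihydroxy-3,8-dimethoxy-4H-chromen-4-one | COc1c(O)cc(O)c2c(=O)c(OC)c(-c3cccc(OCc4ccccc4)c3OCc3ccccc3)oc12
A5 | alternative 3 | kojic acid (5-hydroxy-2-(hydroxymethyl)-4H-pyran-4-one) | OCc1cc(=O)c(O)co1
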